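The route rests on the trisubstituted C7=C8 olefin, the only functional group within ring B (labdane numbering). A ring-closing metathesis between an allyl group on C5 and an isopropenyl group on C9 forms this double bond and closes ring B in one operation; the trans ring fusion follows from the preset C5, C9 and C10 centres. The precursor is a monocyclic ring-A cyclohexanone (C2 carbonyl) carrying the allyl arm and the complete acetoxylated side chain. It comes from a dimedone enol ether by asymmetric allylation, methyl addition with carbonyl transposition, and Sakurai addition of a geranyl-acetate-derived allylsilane. The C2 ketone is finally turned into the 2,3-diol.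

Key step: step 7

Assumption: the (S,S)-configured Trost ligand is taken to give the (R)-ketone 6 in step 4; should the sense of induction be opposite, the (R,R)-ligand is used with no other change.

Step 1
Reactants: 1 geranyl acetate
Product: 2 (2E,6E)-8-hydroxy-3,7-dimethylocta-2,6-dien-1-yl acetate
Conditions: SeO2 (cat.), t-BuOOH (70% aq.), salicylic acid (cat.), CH2Cl2, 23 °C
Reagents that add atoms: selenium dioxide O=[Se]=O (catalytic oxygen carrier); tert-butyl hydroperoxide CC(C)(C)OO
Why: Riley allylic oxidation (ene reaction, then [2,3]-sigmatropic shift) should hydroxylate the (E)-methyl group of the electron-rich terminal alkene, the 2,3-alkene being deactivated by its allylic acetate.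

Step 2
Reactants: 2 (2E,6E)-8-hydroxy-3,7-dimethylocta-2,6-dien-1-yl acetate
Product: 3 (2E,6E)-3,7-dimethyl-8-(trimethylsilyl)octa-2,6-dien-1-yl acetate
Conditions: Me3SiSiMe3, Pd(BF4)2(MeCN)4 (5 mol %), DMSO/MeOH, 50 °C
Reagents that add atoms: hexamethyldisilane C[Si](C)(C)[Si](C)(C)C
Why: palladium-catalysed silylation of an allylic alcohol through a π-allyl intermediate should place silicon at the unsubstituted terminus and keep the (E)-alkene, while the allylic acetate, which is not activated under these conditions, stays untouched.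

Step 3
Reactants: 4 3-ethoxy-5,5-dimethylcyclohex-2-en-1-one
Product: 5 3-ethoxy-5,5-dimethylcyclohexa-1,3-dien-1-yl prop-2-en-1-yl carbonate
Conditions: NaN(SiMe3)2, TMEDA, THF, −78 °C; then ClCO2CH2CH=CH2
Reagents that add atoms: allyl chloroformate C=CCOC(Cl)=O
Why: kinetic α′-deprotonation of the vinylogous ester followed by O-acylation of the sodium enolate (favoured by TMEDA) should give the allyl enol carbonate.

Step 4
Reactants: 5 3-ethoxy-5,5-dimethylcyclohexa-1,3-dien-1-yl prop-2-en-1-yl carbonate
Product: 6 (6R)-3-ethoxy-5,5-dimethyl-6-(prop-2-en-1-yl)cyclohex-2-en-1-one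
Conditions: Pd2(dba)3·CHCl3 (2.5 mol %), (S,S)-ANDEN-phenyl Trost ligand (5.5 mol %), toluene, 23 °C
Reagents that add atoms: none
Why: palladium-catalysed decarboxylative asymmetric allylic alkylation (Tsuji–Trost type) loses CO2 to a ligand-bound π-allylpalladium enolate pair whose recombination at the α′-carbon sets the tertiary stereocentre (C5 of the target) under ligand control, under neutral conditions that should not epimerise it.

Step 5
Reactants: 6 (6R)-3-ethoxy-5,5-dimethyl-6-(prop-2-en-1-yl)cyclohex-2-en-1-one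
Product: 8 (4R)-3,5,5-trimethyl-4-(prop-2-en-1-yl)cyclohex-2-en-1-one, via tertiary allylic carbinol 7 (not isolated)
Conditions: MeLi, CeCl3, THF, −78 °C; then 1 M HCl, THF, 0 °C
Reagents that add atoms: methyllithium [Li]C; water O
Why: Stork–Danheiser alkylative carbonyl transposition, in which the weakly basic organocerium reagent adds 1,2 to the hindered carbonyl without enolising the adjacent stereocentre and acid hydrolysis of the enol ether with loss of water gives the transposed enone; no stereocentre is formed or touched.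

Step 6
Reactants: 8 (4R)-3,5,5-trimethyl-4-(prop-2-en-1-yl)cyclohex-2-en-1-one; 3 (2E,6E)-3,7-dimethyl-8-(trimethylsilyl)octa-2,6-dien-1-yl acetate
Product: 9 (2E,6R)-3,7-dimethyl-6-[(1S,2R)-1,3,3-trimethyl-5-oxo-2-(prop-2-en-1-yl)cyclohexyl]octa-2,7-dien-1-yl acetate
Conditions: TiCl4, CH2Cl2, −78 °C; then aq. NaHCO3
Reagents that add atoms: none
Why: Hosomi–Sakurai conjugate allylation (SE2′, precedented for γ-substituted allylsilanes and 3-methylcyclohex-2-enones), in which the nucleophilic 2-methyl-substituted allylsilane should attack the titanium-activated β-carbon through its γ-carbon anti to the neighbouring allyl group (sets quaternary C10) and through an open transition state that turns the chain away from the allyl-bearing ring carbon (sets C9), creating the isopropenyl group at the same time.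

Step 7
Reactants: 9 (2E,6R)-3,7-dimethyl-6-[(1S,2R)-1,3,3-trimethyl-5-oxo-2-(prop-2-en-1-yl)cyclohexyl]octa-2,7-dien-1-yl acetate
Product: 10 (2E)-3-methyl-5-[(1R,4aR,8aR)-2,5,5,8a-tetramethyl-7-oxo-1,4,4a,5,6,7,8,8a-octahydronaphthalen-1-yl]pent-2-en-1-yl acetate
Conditions: second-generation Grubbs catalyst (5 mol %), CH2Cl2 (5 mM), 40 °C
Reagents that add atoms: none
Why: Ring-closing olefin metathesis by the Chauvin mechanism: the ruthenium alkylidene initiates at the monosubstituted allyl alkene on C5, the new C7 alkylidene adds [2+2] to the 1,1-disubstituted isopropenyl alkene on C9, and cycloreversion releases ethene and the C7=C8 double bond. The closest known reaction type is the closure of 1,7-dienes (one monosubstituted, one 1,1-disubstituted alkene) to 1-methylcyclohexenes with second-generation ruthenium catalysts. Ring B is closed as a six-membered carbocycle by joining the two alkene termini, the most favourable ring size for this reaction. No stereocentre is created: C5, C9 and C10 come from steps 4 and 6, and their relative configuration puts both arms equatorial on ring A, so that only the trans-fused bicycle can form. The step needs chemoselectivity against the trisubstituted C13=C14 alkene and the ketone; the first is secured because that alkene is more substituted, deactivated by its allylic acetate and could only close a five- or nine-membered ring, the second by the functional-group tolerance of the ruthenium carbene. Loss of volatile ethene should make the closure irreversible.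

Step 8
Reactants: 10 (2E)-3-methyl-5-[(1R,4aR,8aR)-2,5,5,8a-tetramethyl-7-oxo-1,4,4a,5,6,7,8,8a-octahydronaphthalen-1-yl]pent-2-en-1-yl acetate
Product: 12 (2E)-5-[(1R,4aS,6R,8aS)-6-(tert-butyldimethylsilyloxy)-2,5,5,8a-tetramethyl-7-oxo-1,4,4a,5,6,7,8,8a-octahydronaphthalen-1-yl]-3-methylpent-2-en-1-yl acetate, via silyl enol ether 11 (not isolated)
Conditions: TBSOTf, Et3N, CH2Cl2, 0 to 23 °C; then DMDO, acetone/CH2Cl2, −78 to −20 °C; SiO2
Reagents that add atoms: tert-butyldimethylsilyl trifluoromethanesulfonate CC(C)(C)[Si](C)(C)OS(=O)(=O)C(F)(F)F; dimethyldioxirane CC1(C)OO1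
Why: Rubottom oxidation, in which equilibrating soft enolisation should favour the C2=C3 silyl enol ether (the double bond avoids the ring-fusion carbon of the trans-fused bicycle), the electron-rich enol ether is epoxidised faster than the two trisubstituted alkenes and from the face opposite the two axial methyl groups, and 1,4-silyl migration gives the axial 3-silyloxy ketone (sets C3).

Step 9
Reactants: 12 (2E)-5-[(1R,4aS,6R,8aS)-6-(tert-butyldimethylsilyloxy)-2,5,5,8a-tetramethyl-7-oxo-1,4,4a,5,6,7,8,8a-octahydronaphthalen-1-yl]-3-methylpent-2-en-1-yl acetate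
Product: 13 (2E)-5-[(1R,4aS,6R,7S,8aS)-6-(tert-butyldimethylsilyloxy)-7-hydroxy-2,5,5,8a-tetramethyl-1,4,4a,5,6,7,8,8a-octahydronaphthalen-1-yl]-3-methylpent-2-en-1-yl acetate
Conditions: Shvo's catalyst Ru2(CO)4(μ-H)[(C4Ph4CO)2H] (2 mol %), i-PrOH, toluene, 90 °C
Reagents that add atoms: none
Why: reversible ruthenium-catalysed transfer hydrogenation should equilibrate the C2 carbinol and funnel it to the equatorial alcohol cis to the C3 oxygen, because the axial epimer suffers two 1,3-diaxial methyl interactions, while the silyl ether keeps C3 out of the redox equilibrium (sets C2).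

Step 10
Reactants: 13 (2E)-5-[(1R,4aS,6R,7S,8aS)-6-(tert-butyldimethylsilyloxy)-7-hydroxy-2,5,5,8a-tetramethyl-1,4,4a,5,6,7,8,8a-octahydronaphthalen-1-yl]-3-methylpent-2-en-1-yl acetate
Product: 14 (2E)-5-[(1R,4aS,6R,7S,8aS)-6,7-dihydroxy-2,5,5,8a-tetramethyl-1,4,4a,5,6,7,8,8a-octahydronaphthalen-1-yl]-3-methylpent-2-en-1-yl acetate
Conditions: HF·pyridine, THF, 0 to 23 °C
Reagents that add atoms: none
Why: fluoride-mediated cleavage of the hindered secondary silyl ether under buffered conditions should leave the allylic acetate and both alkenes untouched.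

Compound list
1 | geranyl acetate, (2E)-3,7-dimethylocta-2,6-dien-1-yl acetate | CC(=O)OC/C=C(\C)CCC=C(C)C | starting material
2 | (2E,6E)-8-hydroxy-3,7-dimethylocta-2,6-dien-1-yl acetate | CC(=O)OC/C=C(\C)CC/C=C(\C)CO | intermediate
3 | (2E,6E)-3,7-dimethyl-8-(trimethylsilyl)octa-2,6-dien-1-yl acetate | CC(=O)OC/C=C(\C)CC/C=C(\C)C[Si](C)(C)C | intermediate
4 | 3-ethoxy-5,5-dimethylcyclohex-2-en-1-one | CCOC1=CC(=O)CC(C)(C)C1 | starting material
5 | 3-ethoxy-5,5-dimethylcyclohexa-1,3-dien-1-yl prop-2-en-1-yl carbonate | C=CCOC(=O)OC1=CC(C)(C)CC(OCC)=C1 | intermediate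
6 | (6R)-3-ethoxy-5,5-dimethyl-6-(prop-2-en-1-yl)cyclohex-2-en-1-one | CCOC1=CC(=O)[C@H](CC=C)C(C)(C)C1 | intermediate
7 | (6R)-3-ethoxy-1,5,5-trimethyl-6-(prop-2-en-1-yl)cyclohex-2-en-1-ol (both C1 epimers) | CCOC1=CC(C)(O)[C@H](CC=C)C(C)(C)C1 | intermediate (not isolated)
8 | (4R)-3,5,5-trimethyl-4-(prop-2-en-1-yl)cyclohex-2-en-1-one | O=C1C=C(C)[C@H](CC=C)C(C)(C)C1 | intermediate
9 | (2E,6R)-3,7-dimethyl-6-[(1S,2R)-1,3,3-trimethyl-5-oxo-2-(prop-2-en-1-yl)cyclohexyl]octa-2,7-dien-1-yl acetate (allyl group and side chain trans on ring A) | CC(=O)OC/C=C(\C)CC[C@H](C(C)=C)[C@]1(C)CC(=O)CC(C)(C)[C@H]1CC=C | intermediate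
10 | (2E)-3-methyl-5-[(1R,4aR,8aR)-2,5,5,8a-tetramethyl-7-oxo-1,4,4a,5,6,7,8,8a-octahydronaphthalen-1-yl]pent-2-en-1-yl acetate (trans-fused) | CC(=O)OC/C=C(\C)CC[C@@H]1C(C)=CC[C@@H]2C(C)(C)CC(=O)C[C@@]12C | intermediate
11 | (2E)-5-[(1R,4aR,8aS)-7-(tert-butyldimethylsilyloxy)-2,5,5,8a-tetramethyl-1,4,4a,5,8,8a-hexahydronaphthalen-1-yl]-3-methylpent-2-en-1-yl acetate | CC(=O)OC/C=C(\C)CC[C@@H]1C(C)=CC[C@@H]2C(C)(C)C=C(O[Si](C)(C)C(C)(C)C)C[C@@]12C | intermediate (not isolated)
12 | (2E)-5-[(1R,4aS,6R,8aS)-6-(tert-butyldimethylsilyloxy)-2,5,5,8a-tetramethyl-7-oxo-1,4,4a,5,6,7,8,8a-octahydronaphthalen-1-yl]-3-methylpent-2-en-1-yl acetate | CC(=O)OC/C=C(\C)CC[C@@H]1C(C)=CC[C@@H]2C(C)(C)[C@@H](O[Si](C)(C)C(C)(C)C)C(=O)C[C@@]12C | intermediate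
13 | (2E)-5-[(1R,4aS,6R,7S,8aS)-6-(tert-butyldimethylsilyloxy)-7-hydroxy-2,5,5,8a-tetramethyl-1,4,4a,5,6,7,8,8a-octahydronaphthalen-1-yl]-3-methylpent-2-en-1-yl acetate | CC(=O)OC/C=C(\C)CC[C@@H]1C(C)=CC[C@@H]2C(C)(C)[C@@H](O[Si](C)(C)C(C)(C)C)[C@@H](O)C[C@@]12C | intermediate
14 | (2E)-5-[(1R,4aS,6R,7S,8aS)-6,7-dihydroxy-2,5,5,8a-tetramethyl-1,4,4a,5,6,7,8,8a-octahydronaphthalen-1-yl]-3-methylpent-2-en-1-yl acetate | CC(=O)OC/C=C(\C)CC[C@@H]1C(C)=CC[C@@H]2C(C)(C)[C@@H](O)[C@@H](O)C[C@@]12C | target

Total step count: 10 (steps 1–2 make the allylsilane, steps 3–10 build and finish the bicycle).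
Longest linear sequence: 8 steps (4 to 14, steps 3–10).

Steps most likely to fail

Step 6. Bond formation at the β-carbon, which is flanked by the allyl-bearing carbon, may be slow, so that protodesilylation of 3 or ionisation of its acetate takes over; the open transition state may also control C9 poorly. The fallback sets out from 8 and returns at 9. It makes the hindered bond with a smaller, stronger π-nucleophile and sets C9 afterwards by enolate alkylation.
- Mukaiyama–Michael addition of 1-(tert-butylthio)-1-(tert-butyldimethylsilyloxy)ethene to 8 (TBSOTf cat., CH2Cl2, −78 °C, silyl transfer) should give silyl enol ether thioester F1, with the new bond anti to the allyl group.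
- Its lithium enolate (LiN(i-Pr)2, THF/HMPA, −78 °C) is alkylated with homoallylic iodide F2. With the C10 methyl eclipsing the enolate (allylic 1,3-strain), the iodide should enter anti to the allyl-bearing ring carbon and give alkylated thioester F3 with the C9 configuration of 9.
- Me2CuLi converts the thioester into methyl ketone F4, and Cp2TiMe2 (toluene, 65 °C) methylenates it to isopropenyl compound F5.
- HF·pyridine removes both silyl groups to give keto alcohol F6, and Ac2O/pyridine gives 9.

Step 9. The equilibration may stall at the kinetically formed axial alcohol, or hydrogen transfer and enolisation may scramble C3. The fallback sets out from 12 and returns at 14. HF·pyridine gives ketol F7. A ketoreductase chosen from a screening panel for α-face hydride delivery (NADPH, glucose/glucose dehydrogenase recycling, phosphate buffer/DMSO, 30 °C) then reduces C2 under enzyme control instead of substrate or thermodynamic control and should give 14 directly.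

Step 4. Enantioinduction may be low at a tertiary α′-carbon next to the quaternary centre, and proton transfer within the palladium enolate may give non-allylated or doubly allylated material. The fallback replaces steps 3–5: it does not use 4–7, sets out from commercially available enone F8 in place of 4, and returns at 8.
- Corey–Bakshi–Shibata reduction ((R)-2-methyl-CBS-oxazaborolidine, BH3·SMe2) should give allylic alcohol F9.
- O-vinylation (ethyl vinyl ether, Hg(OAc)2 cat.) gives vinyl ether F10. Its Claisen rearrangement (toluene, 190 °C) transfers the carbinol configuration suprafacially to the ring carbon next to the gem-dimethyl group and gives aldehyde F11.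
- Wittig methylenation (Ph3P=CH2) gives diene F12, and allylic oxidation of the ring methylene (CrO3·3,5-dimethylpyrazole, CH2Cl2, −20 °C) gives 8.

Further compounds
F1 | step 6 | S-tert-butyl 2-[(1S,6R)-3-(tert-butyldimethylsilyloxy)-1,5,5-trimethyl-6-(prop-2-en-1-yl)cyclohex-2-en-1-yl]ethanethioate | CC(C)(C)SC(=O)C[C@]1(C)C=C(O[Si](C)(C)C(C)(C)C)CC(C)(C)[C@H]1CC=C
F2 | step 6 | (E)-tert-butyl[(5-iodo-3-methylpent-2-en-1-yl)oxy]dimethylsilane | CC(C)(C)[Si](C)(C)OC/C=C(\C)CCI
F3 | step 6 | thioester F1 alkylated at the carbon α to the thioester with the (E)-5-(tert-butyldimethylsilyloxy)-3-methylpent-3-en-1-yl chain (that carbon configured as C9 of 9) | CC(C)(C)[Si](C)(C)OC/C=C(\C)CC[C@H](C(=O)SC(C)(C)C)[C@]1(C)C=C(O[Si](C)(C)C(C)(C)C)CC(C)(C)[C@H]1CC=C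
F4 | step 6 | methyl ketone corresponding to thioester F3 (C(=O)S-tert-butyl replaced by acetyl) | CC(C)(C)[Si](C)(C)OC/C=C(\C)CC[C@H](C(C)=O)[C@]1(C)C=C(O[Si](C)(C)C(C)(C)C)CC(C)(C)[C@H]1CC=C
F5 | step 6 | isopropenyl compound from F4 (acetyl replaced by prop-1-en-2-yl), the bis-silyl analogue of 9 | CC(C)(C)[Si](C)(C)OC/C=C(\C)CC[C@H](C(C)=C)[C@]1(C)C=C(O[Si](C)(C)C(C)(C)C)CC(C)(C)[C@H]1CC=C
F6 | step 6 | (4R,5S)-3,3,5-trimethyl-4-(prop-2-en-1-yl)-5-[(3R,6E)-8-hydroxy-2,6-dimethylocta-1,6-dien-3-yl]cyclohexan-1-one, the deacetyl analogue of 9 | OC/C=C(\C)CC[C@H](C(C)=C)[C@]1(C)CC(=O)CC(C)(C)[C@H]1CC=C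
F7 | step 9 | (2E)-5-[(1R,4aS,6R,8aS)-6-hydroxy-2,5,5,8a-tetramethyl-7-oxo-1,4,4a,5,6,7,8,8a-octahydronaphthalen-1-yl]-3-methylpent-2-en-1-yl acetate | CC(=O)OC/C=C(\C)CC[C@@H]1C(C)=CC[C@@H]2C(C)(C)[C@@H](O)C(=O)C[C@@]12C
F8 | step 4 | 2,4,4-trimethylcyclohex-2-en-1-one | CC1=CC(C)(C)CCC1=O
F9 | step 4 | (1S)-2,4,4-trimethylcyclohex-2-en-1-ol | O[C@@H]1C(C)=CC(C)(C)CC1
F10 | step 4 | (6S)-6-(ethenyloxy)-1,3,3-trimethylcyclohex-1-ene | C=CO[C@@H]1C(C)=CC(C)(C)CC1
F11 | step 4 | 2-[(1R)-2,6,6-trimethylcyclohex-2-en-1-yl]acetaldehyde | C1C=C(C)[C@H](CC=O)C(C)(C)C1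
F12 | step 4 | (6R)-1,5,5-trimethyl-6-(prop-2-en-1-yl)cyclohex-1-ene | C1C=C(C)[C@H](CC=C)C(C)(C)C1
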